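## Retrosynthetic overview

1. Target 30 ⇐ base-free Dess–Martin oxidation of carbinol 29; the two ketone-flanking methines are carried as a protected syn,syn Me/O/Me stereotriad, and the carbinol configuration is irrelevant.
2. Ring A (pentyl pyrone, formed second) ⇐ Ph3P/CCl4 cyclodehydration of triketone 27 ⇐ aldol of aldehyde 18 with ethyl ketone 23 (from pentan-3-one and hexanal).
3. Ring B (ethyl pyrone, formed first) ⇐ the same cyclodehydration of triketone 15 ⇐ aldol of aldehyde 10 with the dianion of 4-methylheptane-3,5-dione 12.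
4. Stereotriad 7 ⇐ substrate-controlled (Felkin, syn) crotylstannane addition to aldehyde 5.
5. Aldehyde 5 ⇐ ene-reductase-catalysed asymmetric C=C reduction of achiral acrylate 2, the only source of absolute configuration.

Assumption: centres that later become sp2 carbon (the carbinol and methyl-bearing centres created in steps 9, 14 and 16) are carried as diastereomer mixtures and written without configuration in the SMILES.

Abbreviations: TBS = tert-butyldimethylsilyl, TES = triethylsilyl.

## Route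

Step 1
Reactants: 1 methyl 2-(hydroxymethyl)prop-2-enoate
Product: 2 methyl 2-{[(tert-butyldimethylsilyl)oxy]methyl}prop-2-enoate
Conditions: TBSCl, imidazole, CH2Cl2, 0 °C → rt
Reagents that add atoms: tert-butyldimethylsilyl chloride, CC(C)(C)[Si](C)(C)Cl
Why: Routine imidazole-promoted silylation of a primary allylic alcohol gives an achiral, lipophilic acrylate that is a good substrate for the bioreduction.

Step 2
Reactants: 2 methyl 2-{[(tert-butyldimethylsilyl)oxy]methyl}prop-2-enoate
Product: 3 methyl (2R)-3-[(tert-butyldimethylsilyl)oxy]-2-methylpropanoate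
Conditions: ene-reductase (Old Yellow Enzyme family, flavin-dependent), NAD+ (cat.), formate dehydrogenase, HCO2Na, KH2PO4/K2HPO4 buffer pH 7.5, t-BuOMe (10% v/v), 30 °C
Reagents that add atoms: none
Why: Biocatalytic asymmetric conjugate reduction by an ene-reductase, in which the reduced flavin delivers hydride to the terminal CH2 and an active-site tyrosine protonates the α-carbon from the opposite face, so the enzyme's binding mode sets the first stereocentre as R in high ee.

Step 3
Reactants: 3 methyl (2R)-3-[(tert-butyldimethylsilyl)oxy]-2-methylpropanoate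
Product: 4 (2S)-3-[(tert-butyldimethylsilyl)oxy]-2-methylpropan-1-ol
Conditions: i-Bu2AlH (2.3 equiv), CH2Cl2, −78 → 0 °C; aq. KNaC4H4O6
Reagents that add atoms: none
Why: Aluminium hydride reduction of the ester to the primary alcohol leaves the stereocentre untouched (the descriptor changes only because the CIP priorities change).

Step 4
Reactants: 4 (2S)-3-[(tert-butyldimethylsilyl)oxy]-2-methylpropan-1-ol
Product: 5 (2R)-3-[(tert-butyldimethylsilyl)oxy]-2-methylpropanal
Conditions: Dess–Martin periodinane, pyridine, CH2Cl2, 0 °C → rt; used at once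
Reagents that add atoms: none
Why: Pyridine-buffered Dess–Martin oxidation gives the α-chiral aldehyde without epimerisation when it is used crude and immediately.

Step 5
Reactants: 5 (2R)-3-[(tert-butyldimethylsilyl)oxy]-2-methylpropanal; 6 tributyl(but-2-en-1-yl)stannane (E/Z mixture)
Product: 7 (2R,3R,4S)-1-[(tert-butyldimethylsilyl)oxy]-2,4-dimethylhex-5-en-3-ol
Conditions: BF3·OEt2 (1.2 equiv), CH2Cl2, −78 °C; aq. NaHCO3; chromatography on KF-doped silica
Reagents that add atoms: none
Why: Keck-type Lewis-acid crotylstannane addition through an open antiperiplanar transition state gives the 3,4-syn relationship from either stannane geometry, and Felkin–Anh attack on the non-chelated BF3-bound β-silyloxy aldehyde gives 2,3-syn, so C3 (R) and C4 (S) are set by substrate control from C2.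

Step 6
Reactants: 7 (2R,3R,4S)-1-[(tert-butyldimethylsilyl)oxy]-2,4-dimethylhex-5-en-3-ol
Product: 8 (2R,3R,4S)-1,3-bis[(tert-butyldimethylsilyl)oxy]-2,4-dimethylhex-5-ene
Conditions: t-BuMe2SiOTf, 2,6-lutidine, CH2Cl2, −78 → 0 °C
Reagents that add atoms: tert-butyldimethylsilyl trifluoromethanesulfonate, CC(C)(C)[Si](C)(C)OS(=O)(=O)C(F)(F)F
Why: The silyl triflate silylates even this doubly flanked secondary alcohol, giving a hindered ether that survives every later step until the deliberate HF cleavage.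

Step 7
Reactants: 8 (2R,3R,4S)-1,3-bis[(tert-butyldimethylsilyl)oxy]-2,4-dimethylhex-5-ene
Product: 10 (2R,3S,4R)-3,5-bis[(tert-butyldimethylsilyl)oxy]-2,4-dimethylpentanal, via secondary ozonide 9 (not isolated)
Conditions: O3, CH2Cl2, −78 °C; then Ph3P, −78 °C → rt
Reagents that add atoms: ozone, [O-][O+]=O
Why: Ozonolysis with reductive work-up cleaves the terminal vinyl group to the aldehyde under neutral conditions that do not epimerise the α-centre.

Step 8
Reactants: 11 heptane-3,5-dione
Product: 12 4-methylheptane-3,5-dione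
Conditions: MeI (1.1 equiv), K2CO3, acetone, reflux; distillation
Reagents that add atoms: iodomethane, CI
Why: C-alkylation (SN2) of the potassium enolate of a β-diketone at its central carbon is a standard, scalable reaction.

Step 9
Reactants: 10 (2R,3S,4R)-3,5-bis[(tert-butyldimethylsilyl)oxy]-2,4-dimethylpentanal; 12 4-methylheptane-3,5-dione (1.5 equiv)
Product: 14 (8S,9S,10R)-9,11-bis[(tert-butyldimethylsilyl)oxy]-7-hydroxy-4,6,8,10-tetramethylundecane-3,5-dione (mixture at C4, C6, C7), via dilithium dienolate 13 (not isolated)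
Conditions: 12, LiN(i-Pr)2 (commercial solution, 2.1 equiv per 12), THF, −78 → 0 °C; then 10, −78 °C; aq. NH4Cl
Reagents that add atoms: none
Why: Hauser-type β-diketone dianion aldol, in which the terminal carbanion of the 1,3-dianion adds to the aldehyde at −78 °C faster than it enolises it, and the unselectively formed new centres all become sp2 later.

Step 10
Reactants: 14 (8S,9S,10R)-9,11-bis[(tert-butyldimethylsilyl)oxy]-7-hydroxy-4,6,8,10-tetramethylundecane-3,5-dione
Product: 15 (8R,9S,10R)-9,11-bis[(tert-butyldimethylsilyl)oxy]-4,6,8,10-tetramethylundecane-3,5,7-trione (mixture at C4, C6; keto–enol tautomers)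
Conditions: Dess–Martin periodinane (2 equiv), pyridine, CH2Cl2, rt
Reagents that add atoms: none
Why: Dess–Martin oxidation of the β-hydroxy ketone to the 1,3,5-triketone is mild and buffered, so the C8 methine next to the new carbonyl keeps its configuration.

Step 11
Reactants: 15 (8R,9S,10R)-9,11-bis[(tert-butyldimethylsilyl)oxy]-4,6,8,10-tetramethylundecane-3,5,7-trione
Product: 16 2-[(2R,3S,4R)-3,5-bis[(tert-butyldimethylsilyl)oxy]-4-methylpentan-2-yl]-6-ethyl-3,5-dimethyl-4H-pyran-4-one
Conditions: Ph3P (5 equiv), CCl4, THF, rt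
Reagents that add atoms: none
Why: Yamamura-type cyclodehydration of a β-triketone, in which O-phosphonium activation of one terminal enol and attack by the other terminal enol oxygen closes ring B under near-neutral conditions that preserve the adjacent stereocentre.

Step 12
Reactants: 16 2-[(2R,3S,4R)-3,5-bis[(tert-butyldimethylsilyl)oxy]-4-methylpentan-2-yl]-6-ethyl-3,5-dimethyl-4H-pyran-4-one
Product: 17 2-[(2R,3S,4R)-3-[(tert-butyldimethylsilyl)oxy]-5-hydroxy-4-methylpentan-2-yl]-6-ethyl-3,5-dimethyl-4H-pyran-4-one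
Conditions: HF·pyridine, pyridine, THF, 0 °C → rt
Reagents that add atoms: none
Why: Buffered HF·pyridine cleaves the unhindered primary silyl ether much faster than the secondary one flanked by two branched carbons, and the pyrone is inert to fluoride.

Step 13
Reactants: 17 2-[(2R,3S,4R)-3-[(tert-butyldimethylsilyl)oxy]-5-hydroxy-4-methylpentan-2-yl]-6-ethyl-3,5-dimethyl-4H-pyran-4-one
Product: 18 (2S,3R,4R)-3-[(tert-butyldimethylsilyl)oxy]-4-(6-ethyl-3,5-dimethyl-4-oxo-4H-pyran-2-yl)-2-methylpentanal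
Conditions: Dess–Martin periodinane, pyridine, CH2Cl2, 0 °C → rt; used at once
Reagents that add atoms: none
Why: Buffered Dess–Martin oxidation of the primary alcohol gives the α-chiral aldehyde without epimerisation and does not touch the pyrone.

Step 14
Reactants: 19 pentan-3-one; 20 hexanal
Product: 22 5-hydroxy-4-methyldecan-3-one (racemic syn/anti mixture), via lithium enolate 21 (not isolated)
Conditions: LiN(i-Pr)2 (commercial solution), THF, −78 °C; then hexanal, −78 °C; aq. NH4Cl
Reagents that add atoms: none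
Why: Kinetic lithium aldol addition of a symmetrical ketone to an unbranched aldehyde is dependable, and both new centres later become sp2.

Step 15
Reactants: 22 5-hydroxy-4-methyldecan-3-one
Product: 23 4-methyl-5-[(triethylsilyl)oxy]decan-3-one
Conditions: Et3SiCl, imidazole, DMF, rt
Reagents that add atoms: chlorotriethylsilane, CC[Si](Cl)(CC)CC
Why: Triethylsilyl protection blocks retro-aldol and dianion chemistry in the next enolisation and can later be removed in the presence of the hindered TBS ether.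

Step 16
Reactants: 18 (2S,3R,4R)-3-[(tert-butyldimethylsilyl)oxy]-4-(6-ethyl-3,5-dimethyl-4-oxo-4H-pyran-2-yl)-2-methylpentanal; 23 4-methyl-5-[(triethylsilyl)oxy]decan-3-one (1.2 equiv)
Product: 25 2-[(2R,3S,4R)-3-[(tert-butyldimethylsilyl)oxy]-5-hydroxy-4,6,8-trimethyl-7-oxo-9-[(triethylsilyl)oxy]tetradecan-2-yl]-6-ethyl-3,5-dimethyl-4H-pyran-4-one (mixture at C5, C6, C8, C9), via lithium enolate 24 (not isolated)
Conditions: 23, LiN(SiMe3)2 (commercial solution, 1.1 equiv), THF, −78 °C; then 18, −78 °C, 30 min; aq. NH4Cl at −78 °C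
Reagents that add atoms: none
Why: Kinetic deprotonation at the less hindered ethyl CH2 gives the lithium enolate, whose aldol addition to the aldehyde at −78 °C outruns proton transfer from the pyrone side chains, and the new centres are destined for oxidation.

Step 17
Reactants: 25 (aldol adduct above)
Product: 26 2-[(2R,3S,4R)-3-[(tert-butyldimethylsilyl)oxy]-5,9-dihydroxy-4,6,8-trimethyl-7-oxotetradecan-2-yl]-6-ethyl-3,5-dimethyl-4H-pyran-4-one (mixture at C5, C6, C8, C9)
Conditions: HF·pyridine, pyridine, THF, 0 °C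
Reagents that add atoms: none
Why: The triethylsilyl ether is far more labile to buffered HF·pyridine than the hindered secondary TBS ether, so only the former is cleaved.

Step 18
Reactants: 26 (diol above)
Product: 27 2-[(2R,3R,4S)-3-[(tert-butyldimethylsilyl)oxy]-4,6,8-trimethyl-5,7,9-trioxotetradecan-2-yl]-6-ethyl-3,5-dimethyl-4H-pyran-4-one (mixture at C6, C8; keto–enol tautomers)
Conditions: Dess–Martin periodinane (4 equiv), pyridine, CH2Cl2, rt
Reagents that add atoms: none
Why: Double Dess–Martin oxidation of the two β-hydroxy groups converges all diastereomers on a single 1,3,5-triketone without epimerising the adjacent C4 methine.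

Step 19
Reactants: 27 (triketone above)
Product: 28 2-[(2S,3R,4R)-3-[(tert-butyldimethylsilyl)oxy]-4-(6-ethyl-3,5-dimethyl-4-oxo-4H-pyran-2-yl)pentan-2-yl]-3,5-dimethyl-6-pentyl-4H-pyran-4-one
Conditions: Ph3P (5 equiv), CCl4, THF, rt
Reagents that add atoms: none
Why: The same near-neutral Yamamura-type cyclodehydration closes ring A from the triketone while ring B and both methine stereocentres are unaffected.

Step 20
Reactants: 28 (bis-pyrone silyl ether above)
Product: 29 2-[(2S,3R,4R)-4-(6-ethyl-3,5-dimethyl-4-oxo-4H-pyran-2-yl)-3-hydroxypentan-2-yl]-3,5-dimethyl-6-pentyl-4H-pyran-4-one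
Conditions: 48% aq. HF, MeCN, rt (→ 40 °C if slow)
Reagents that add atoms: none
Why: Aqueous HF in acetonitrile removes even a hindered secondary TBS ether, γ-pyrones are stable to it, and at the carbinol stage the methines are not yet activated towards enolisation.

Step 21
Reactants: 29 (bis-pyrone carbinol above)
Product: 30 2-[(2R,4S)-4-(6-ethyl-3,5-dimethyl-4-oxo-4H-pyran-2-yl)-3-oxopentan-2-yl]-3,5-dimethyl-6-pentyl-4H-pyran-4-one (target)
Conditions: Dess–Martin periodinane (1.5 equiv), water-saturated CH2Cl2, 0 °C → rt, 30 min; brief aq. Na2S2O3/NaHCO3 wash; rapid chromatography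
Reagents that add atoms: none
Why: Base-free Dess–Martin oxidation converts the carbinol into the ketone without enolising the two now doubly activated methines, so the R centre (ring A side, from step 2) and the S centre (ring B side, from step 5) are retained.

## Compound list

1 | methyl 2-(hydroxymethyl)prop-2-enoate | C=C(CO)C(=O)OC | starting material
2 | methyl 2-{[(tert-butyldimethylsilyl)oxy]methyl}prop-2-enoate | C=C(CO[Si](C)(C)C(C)(C)C)C(=O)OC | intermediate
3 | methyl (2R)-3-[(tert-butyldimethylsilyl)oxy]-2-methylpropanoate | COC(=O)[C@H](C)CO[Si](C)(C)C(C)(C)C | intermediate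
4 | (2S)-3-[(tert-butyldimethylsilyl)oxy]-2-methylpropan-1-ol | OC[C@H](C)CO[Si](C)(C)C(C)(C)C | intermediate
5 | (2R)-3-[(tert-butyldimethylsilyl)oxy]-2-methylpropanal | O=C[C@H](C)CO[Si](C)(C)C(C)(C)C | intermediate
6 | tributyl(but-2-en-1-yl)stannane (crotyltributylstannane, E/Z mixture) | CC=CC[Sn](CCCC)(CCCC)CCCC | starting material
7 | (2R,3R,4S)-1-[(tert-butyldimethylsilyl)oxy]-2,4-dimethylhex-5-en-3-ol | CC(C)(C)[Si](C)(C)OC[C@@H](C)[C@H](O)[C@@H](C)C=C | intermediate
8 | (2R,3R,4S)-1,3-bis[(tert-butyldimethylsilyl)oxy]-2,4-dimethylhex-5-ene | CC(C)(C)[Si](C)(C)OC[C@@H](C)[C@H](O[Si](C)(C)C(C)(C)C)[C@@H](C)C=C | intermediate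
9 | secondary ozonide (1,2,4-trioxolane) of 8, side chain as in 8, mixture at the ring carbon | CC(C)(C)[Si](C)(C)OC[C@@H](C)[C@H](O[Si](C)(C)C(C)(C)C)[C@@H](C)C1OCOO1 | intermediate
10 | (2R,3S,4R)-3,5-bis[(tert-butyldimethylsilyl)oxy]-2,4-dimethylpentanal | CC(C)(C)[Si](C)(C)OC[C@@H](C)[C@H](O[Si](C)(C)C(C)(C)C)[C@@H](C)C=O | intermediate
11 | heptane-3,5-dione | CCC(=O)CC(=O)CC | starting material
12 | 4-methylheptane-3,5-dione | CCC(=O)C(C)C(=O)CC | intermediate
13 | dilithium dienolate (1,3-dianion) of 12 | [Li+].[Li+].CC=C([O-])C(C)=C([O-])CC | intermediate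
14 | (8S,9S,10R)-9,11-bis[(tert-butyldimethylsilyl)oxy]-7-hydroxy-4,6,8,10-tetramethylundecane-3,5-dione (mixture at C4, C6, C7) | CC(C)(C)[Si](C)(C)OC[C@@H](C)[C@H](O[Si](C)(C)C(C)(C)C)[C@@H](C)C(O)C(C)C(=O)C(C)C(=O)CC | intermediate
15 | (8R,9S,10R)-9,11-bis[(tert-butyldimethylsilyl)oxy]-4,6,8,10-tetramethylundecane-3,5,7-trione (mixture at C4, C6) | CC(C)(C)[Si](C)(C)OC[C@@H](C)[C@H](O[Si](C)(C)C(C)(C)C)[C@@H](C)C(=O)C(C)C(=O)C(C)C(=O)CC | intermediate
16 | 2-[(2R,3S,4R)-3,5-bis[(tert-butyldimethylsilyl)oxy]-4-methylpentan-2-yl]-6-ethyl-3,5-dimethyl-4H-pyran-4-one | CC(C)(C)[Si](C)(C)OC[C@@H](C)[C@H](O[Si](C)(C)C(C)(C)C)[C@@H](C)c1oc(CC)c(C)c(=O)c1C | intermediate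
17 | 2-[(2R,3S,4R)-3-[(tert-butyldimethylsilyl)oxy]-5-hydroxy-4-methylpentan-2-yl]-6-ethyl-3,5-dimethyl-4H-pyran-4-one | OC[C@@H](C)[C@H](O[Si](C)(C)C(C)(C)C)[C@@H](C)c1oc(CC)c(C)c(=O)c1C | intermediate
18 | (2S,3R,4R)-3-[(tert-butyldimethylsilyl)oxy]-4-(6-ethyl-3,5-dimethyl-4-oxo-4H-pyran-2-yl)-2-methylpentanal | O=C[C@@H](C)[C@H](O[Si](C)(C)C(C)(C)C)[C@@H](C)c1oc(CC)c(C)c(=O)c1C | intermediate
19 | pentan-3-one | CCC(=O)CC | starting material
20 | hexanal | CCCCCC=O | starting material
21 | lithium enolate of pentan-3-one | [Li+].CC=C([O-])CC | intermediate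
22 | 5-hydroxy-4-methyldecan-3-one (racemic syn/anti mixture) | CCCCCC(O)C(C)C(=O)CC | intermediate
23 | 4-methyl-5-[(triethylsilyl)oxy]decan-3-one (racemic diastereomer mixture) | CCCCCC(O[Si](CC)(CC)CC)C(C)C(=O)CC | intermediate
24 | lithium enolate of 23 (ethyl side) | [Li+].CCCCCC(O[Si](CC)(CC)CC)C(C)C([O-])=CC | intermediate
25 | 2-[(2R,3S,4R)-3-[(tert-butyldimethylsilyl)oxy]-5-hydroxy-4,6,8-trimethyl-7-oxo-9-[(triethylsilyl)oxy]tetradecan-2-yl]-6-ethyl-3,5-dimethyl-4H-pyran-4-one (mixture at C5, C6, C8, C9) | CCCCCC(O[Si](CC)(CC)CC)C(C)C(=O)C(C)C(O)[C@@H](C)[C@H](O[Si](C)(C)C(C)(C)C)[C@@H](C)c1oc(CC)c(C)c(=O)c1C | intermediate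
26 | 2-[(2R,3S,4R)-3-[(tert-butyldimethylsilyl)oxy]-5,9-dihydroxy-4,6,8-trimethyl-7-oxotetradecan-2-yl]-6-ethyl-3,5-dimethyl-4H-pyran-4-one (mixture at C5, C6, C8, C9) | CCCCCC(O)C(C)C(=O)C(C)C(O)[C@@H](C)[C@H](O[Si](C)(C)C(C)(C)C)[C@@H](C)c1oc(CC)c(C)c(=O)c1C | intermediate
27 | 2-[(2R,3R,4S)-3-[(tert-butyldimethylsilyl)oxy]-4,6,8-trimethyl-5,7,9-trioxotetradecan-2-yl]-6-ethyl-3,5-dimethyl-4H-pyran-4-one (mixture at C6, C8) | CCCCCC(=O)C(C)C(=O)C(C)C(=O)[C@@H](C)[C@H](O[Si](C)(C)C(C)(C)C)[C@@H](C)c1oc(CC)c(C)c(=O)c1C | intermediate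
28 | 2-[(2S,3R,4R)-3-[(tert-butyldimethylsilyl)oxy]-4-(6-ethyl-3,5-dimethyl-4-oxo-4H-pyran-2-yl)pentan-2-yl]-3,5-dimethyl-6-pentyl-4H-pyran-4-one | CCCCCc1oc([C@@H](C)[C@H](O[Si](C)(C)C(C)(C)C)[C@@H](C)c2oc(CC)c(C)c(=O)c2C)c(C)c(=O)c1C | intermediate
29 | 2-[(2S,3R,4R)-4-(6-ethyl-3,5-dimethyl-4-oxo-4H-pyran-2-yl)-3-hydroxypentan-2-yl]-3,5-dimethyl-6-pentyl-4H-pyran-4-one | CCCCCc1oc([C@@H](C)[C@H](O)[C@@H](C)c2oc(CC)c(C)c(=O)c2C)c(C)c(=O)c1C | intermediate
30 | 2-[(2R,4S)-4-(6-ethyl-3,5-dimethyl-4-oxo-4H-pyran-2-yl)-3-oxopentan-2-yl]-3,5-dimethyl-6-pentyl-4H-pyran-4-one | CCCCCc1oc([C@@H](C)C(=O)[C@@H](C)c2oc(CC)c(C)c(=O)c2C)c(C)c(=O)c1C | target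

## Step count and risks

Total steps: 21. Longest linear sequence: 18 (steps 1–7, 9–13, 16–21); steps 8 and 14–15 are side branches.

**Step 9 (dianion aldol).** The strongly basic dianion may enolise aldehyde 10 or give poor conversion. The fallback sets out from 10 and pentan-3-one 19 and comes back at triketone 15. Lithium enolate 21 is added to propanal to give 5-hydroxy-4-methylheptan-3-one F1, which is silylated (Et3SiCl, imidazole) to 4-methyl-5-[(triethylsilyl)oxy]heptan-3-one F2. LiN(SiMe3)2 (THF, −78 °C) converts this into its lithium enolate F3, which adds to 10 to give the silyl-protected aldol adduct F4. Pyridinium p-toluenesulfonate in MeOH at 0 °C removes only the triethylsilyl group (the primary TBS ether is much slower) to give the dihydroxy ketone F5, and double Dess–Martin oxidation gives 15.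

**Step 11 (Ph3P/CCl4 cyclodehydration; the same risk applies to step 19).** Ring closure may be sluggish, or the methine next to the triketone may epimerise. The fallback sets out from 14, bypasses 15, and comes back at 16. Acid-catalysed cyclodehydration of the δ-hydroxy-β-diketone (p-TsOH cat., CH2Cl2, rt) gives the dihydropyranone F6, in which the side-chain methine is attached to an sp3 carbon and cannot enolise. Soft enolisation (Me3SiOTf, Et3N, CH2Cl2, 0 °C) gives the 4-silyloxy-2H-pyran F7. DDQ (CH2Cl2, 0 °C) then abstracts hydride from C2, next to the ring oxygen, and loss of the silyl group from the resulting pyrylium ion gives pyrone 16.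

**Step 16 (enolate aldol onto the pyrone-bearing aldehyde).** Under basic conditions, proton transfer from the pyrone side chains or epimerisation α to the aldehyde could compete. The fallback sets out from 23 and 18 and comes back at 25. Enolate 24 is trapped with Me3SiCl and the enol silane F8 is isolated. It is combined with 18 under BF3·OEt2 (2.5 equiv, CH2Cl2, −78 °C) in a Mukaiyama aldol addition, which gives 25 after aqueous work-up with no basic species present.

## Further compounds

F1 | step 9 | 5-hydroxy-4-methylheptan-3-one (diastereomer mixture) | CCC(O)C(C)C(=O)CC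
F2 | step 9 | 4-methyl-5-[(triethylsilyl)oxy]heptan-3-one | CCC(O[Si](CC)(CC)CC)C(C)C(=O)CC
F3 | step 9 | lithium enolate of F2 (ethyl side) | [Li+].CCC(O[Si](CC)(CC)CC)C(C)C([O-])=CC
F4 | step 9 | (8S,9S,10R)-9,11-bis[(tert-butyldimethylsilyl)oxy]-7-hydroxy-4,6,8,10-tetramethyl-3-[(triethylsilyl)oxy]undecan-5-one (mixture at C3, C4, C6, C7) | CC(C)(C)[Si](C)(C)OC[C@@H](C)[C@H](O[Si](C)(C)C(C)(C)C)[C@@H](C)C(O)C(C)C(=O)C(C)C(O[Si](CC)(CC)CC)CC
F5 | step 9 | (8S,9S,10R)-9,11-bis[(tert-butyldimethylsilyl)oxy]-3,7-dihydroxy-4,6,8,10-tetramethylundecan-5-one (mixture at C3, C4, C6, C7) | CC(C)(C)[Si](C)(C)OC[C@@H](C)[C@H](O[Si](C)(C)C(C)(C)C)[C@@H](C)C(O)C(C)C(=O)C(C)C(O)CC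
F6 | step 11 | 2-[(2S,3S,4R)-3,5-bis[(tert-butyldimethylsilyl)oxy]-4-methylpentan-2-yl]-6-ethyl-3,5-dimethyl-2,3-dihydro-4H-pyran-4-one (mixture at ring C2, C3) | CC(C)(C)[Si](C)(C)OC[C@@H](C)[C@H](O[Si](C)(C)C(C)(C)C)[C@@H](C)C1OC(CC)=C(C)C(=O)C1C
F7 | step 11 | 2-[(2S,3S,4R)-3,5-bis[(tert-butyldimethylsilyl)oxy]-4-methylpentan-2-yl]-6-ethyl-3,5-dimethyl-4-[(trimethylsilyl)oxy]-2H-pyran (mixture at ring C2) | CC(C)(C)[Si](C)(C)OC[C@@H](C)[C@H](O[Si](C)(C)C(C)(C)C)[C@@H](C)C1OC(CC)=C(C)C(O[Si](C)(C)C)=C1C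
F8 | step 16 | 4-methyl-5-[(triethylsilyl)oxy]-3-[(trimethylsilyl)oxy]dec-2-ene (enol silane of 23) | CCCCCC(O[Si](CC)(CC)CC)C(C)C(O[Si](C)(C)C)=CC
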